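**Retrosynthetic overview**
- The target is (−)-epicatechin 3-O-gallate-(4β→8)-(−)-epigallocatechin 3-O-gallate-(4β→8)-(+)-catechin 3-O-gallate; the last step is global hydrogenolysis of 22 benzyl ethers and one C8 bromine cap.
- Key disconnections are the two interflavan C4–C8 bonds. Each is made by an intermolecular Michael-type (1,6-conjugate) addition of ring-A C8 of the lower fragment (a phloroglucinol-type aryl enol ether) to a C4 para-quinone-methide oxocarbenium ion released from a 4-(2-ethoxyethoxy) unit. The lower bond is made first, then the upper bond.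
- The three fragments come from (−)-epicatechin, (−)-EGCG (degalloylated enzymatically to (−)-epigallocatechin before protection) and (+)-catechin, so all C2/C3 centres are chiral-pool. The galloyl esters are installed before the couplings so that the 3-acyloxy group directs attack to the β-face (3,4-trans).
- No ring is formed in the route: all A rings, pyran rings and B rings are carried intact from the natural flavan-3-ols. The assembly order is bottom + middle, then top.

Assumption: compounds 1, 5, 7 and 12 and the enzyme tannase are bought; "4β" means trans to the 3-oxygen of these 2,3-cis units.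

**Route**

Step 1
Reactants: 1 (−)-epicatechin
Product: 2 5,7,3',4'-tetra-O-benzyl-(−)-epicatechin
Conditions: BnBr (4.4 equiv), K2CO3 (5 equiv), DMF, 0 °C to rt, Ar, 24 h
Reagents that add atoms: benzyl bromide, BrCc1ccccc1
Why: Williamson etherification with K2CO3 alkylates only the four acidic phenols, leaves the secondary 3-OH free and touches no stereocentre.

Step 2
Reactants: 2 5,7,3',4'-tetra-O-benzyl-(−)-epicatechin
Product: 3 (2R,3R,4S)-5,7,3',4'-tetra-O-benzyl-4β-(2-ethoxyethoxy)epicatechin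
Conditions: DDQ (2 equiv), 2-ethoxyethanol (10 equiv), CH2Cl2, rt, 2 h
Reagents that add atoms: 2-ethoxyethanol, CCOCCO
Why: DDQ benzylic oxidation (hydride abstraction at C4, activated by the ortho and para benzyloxy groups of ring A) with capture by the alcohol anti to the α-oriented 2-aryl and 3-OH groups gives the 3,4-trans ether, and this C4 centre is only a leaving-group site that is erased in step 12.

Step 3
Reactants: 3 (2R,3R,4S)-5,7,3',4'-tetra-O-benzyl-4β-(2-ethoxyethoxy)epicatechin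
Product: 4 (2R,3R,4S)-8-bromo-5,7,3',4'-tetra-O-benzyl-4β-(2-ethoxyethoxy)epicatechin
Conditions: NBS (1.05 equiv), CH2Cl2, −78 to −15 °C
Reagents that add atoms: N-bromosuccinimide, O=C1CCC(=O)N1Br
Why: Electrophilic aromatic bromination goes to C8, the most accessible and most nucleophilic position of the phloroglucinol-type ring A, and the bromine acts as a removable cap that later prevents the electrophile from adding to itself.

Step 4
Reactants: 4 (2R,3R,4S)-8-bromo-5,7,3',4'-tetra-O-benzyl-4β-(2-ethoxyethoxy)epicatechin; 5 3,4,5-tris(benzyloxy)benzoic acid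
Product: 6 8-bromo-5,7,3',4'-tetra-O-benzyl-4β-(2-ethoxyethoxy)epicatechin 3-O-[3,4,5-tris(benzyloxy)benzoate] (top electrophile)
Conditions: 5 (2 equiv), dicyclohexylcarbodiimide (2 equiv), 4-dimethylaminopyridine (0.5 equiv), CH2Cl2, rt, 24 h
Reagents that add atoms: none
Why: Steglich esterification acylates the only free hydroxyl with retention at C3 under neutral conditions that leave the acid-labile C4 ether and the aryl bromide intact.

Step 5
Reactants: 7 (−)-epigallocatechin 3-O-gallate (EGCG)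
Product: 8 (−)-epigallocatechin
Conditions: tannase (tannin acyl hydrolase from Aspergillus oryzae, cat.), 50 mM NaOAc/AcOH buffer (CH3CO2Na/CH3CO2H) pH 5.5, 35 °C, N2, 4 h; EtOAc extraction, Sephadex LH-20
Reagents that add atoms: none
Why: Enzymatic ester hydrolysis by tannase is specific for galloyl esters and cleaves at the acyl carbon, so the C3–O bond and both stereocentres are untouched, while the mildly acidic, oxygen-free medium prevents C2 epimerisation and autoxidation of the pyrogallol ring.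

Step 6
Reactants: 8 (−)-epigallocatechin
Product: 9 5,7,3',4',5'-penta-O-benzyl-(−)-epigallocatechin
Conditions: BnBr (5.5 equiv), K2CO3 (6 equiv), degassed DMF, 0 °C to rt, Ar, 24 h
Reagents that add atoms: benzyl bromide, BrCc1ccccc1
Why: Williamson etherification under oxygen-free conditions alkylates only the five acidic phenols, leaves the secondary 3-OH free and is fast enough at or below room temperature to outrun base-induced C2 epimerisation, so no stereocentre is touched.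

Step 7
Reactants: 9 5,7,3',4',5'-penta-O-benzyl-(−)-epigallocatechin
Product: 10 (2R,3R,4S)-5,7,3',4',5'-penta-O-benzyl-4β-(2-ethoxyethoxy)epigallocatechin
Conditions: DDQ (2 equiv), 2-ethoxyethanol (10 equiv), CH2Cl2, rt, 2 h
Reagents that add atoms: 2-ethoxyethanol, CCOCCO
Why: The same DDQ benzylic oxidation as in step 2 functionalises C4 selectively because only that C–H is activated by ring A, giving the 3,4-trans ether whose C4 configuration is later erased.

Step 8
Reactants: 10 (2R,3R,4S)-5,7,3',4',5'-penta-O-benzyl-4β-(2-ethoxyethoxy)epigallocatechin; 5 3,4,5-tris(benzyloxy)benzoic acid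
Product: 11 5,7,3',4',5'-penta-O-benzyl-4β-(2-ethoxyethoxy)epigallocatechin 3-O-[3,4,5-tris(benzyloxy)benzoate] (middle electrophile)
Conditions: 5 (2 equiv), dicyclohexylcarbodiimide (2 equiv), 4-dimethylaminopyridine (0.5 equiv), CH2Cl2, rt, 24 h
Reagents that add atoms: none
Why: Steglich esterification of the single free hydroxyl proceeds with retention at C3 and without disturbing the C4 ether.

Step 9
Reactants: 12 (+)-catechin
Product: 13 5,7,3',4'-tetra-O-benzyl-(+)-catechin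
Conditions: BnBr (4.4 equiv), K2CO3 (5 equiv), DMF, 0 °C to rt, Ar, 24 h
Reagents that add atoms: benzyl bromide, BrCc1ccccc1
Why: Williamson etherification is selective for the four phenols over the 3-OH and leaves the 2,3-trans stereocentres unchanged.

Step 10
Reactants: 13 5,7,3',4'-tetra-O-benzyl-(+)-catechin; 5 3,4,5-tris(benzyloxy)benzoic acid
Product: 14 5,7,3',4'-tetra-O-benzyl-(+)-catechin 3-O-[3,4,5-tris(benzyloxy)benzoate] (bottom nucleophile)
Conditions: 5 (1.5 equiv), dicyclohexylcarbodiimide (1.5 equiv), 4-dimethylaminopyridine (0.3 equiv), CH2Cl2, rt, 16 h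
Reagents that add atoms: none
Why: Steglich esterification of the unhindered equatorial 3-OH proceeds with retention and leaves ring-A C8 free as the nucleophilic site.

Step 11
Reactants: 11 middle electrophile; 14 bottom nucleophile (3 equiv, excess recovered)
Product: 16 protected lower dimer [penta-O-benzyl-EGC tribenzylgallate-(4β→8)-tetra-O-benzylcatechin tribenzylgallate], via middle-unit para-quinone-methide oxocarbenium triflate 15 (not isolated)
Conditions: TMSOTf (Me3SiOSO2CF3, 0.2 equiv), CH2Cl2, 4 Å molecular sieves, −78 to −40 °C, 30 min; NaHCO3 quench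
Reagents that add atoms: none
Why: TMSOTf ionises the C4 ether to the 7-O-benzyl para-quinone-methide oxocarbenium ion, and C8 of ring A of 14 adds to its C4 terminus in an intermolecular Michael-type 1,6-conjugate addition (vinylogous Mukaiyama–Michael, equally a Friedel–Crafts alkylation), attacking the β-face anti to the 3-O-galloyl group, whose carbonyl shields the α-face as an acyloxonium, so the new C4 centre is 3,4-trans (4β); C8 reacts rather than C6, as is general for 5,7-di-O-benzyl flavan-3-ols, because C6 is flanked by two benzyloxy groups, and the excess of 14 suppresses self-addition of 11.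

Step 12
Reactants: 6 top electrophile (1.3 equiv); 16 protected lower dimer
Product: 18 protected trimer [8-bromo-tetra-O-benzylepicatechin tribenzylgallate-(4β→8)-penta-O-benzyl-EGC tribenzylgallate-(4β→8)-tetra-O-benzylcatechin tribenzylgallate], via top-unit para-quinone-methide oxocarbenium triflate 17 (not isolated)
Conditions: TMSOTf (Me3SiOSO2CF3, 0.3 equiv), CH2Cl2, 4 Å molecular sieves, −78 to −30 °C, 1 h; NaHCO3 quench
Reagents that add atoms: none
Why: The same Michael-type 1,6-conjugate addition joins the only unhindered nucleophilic carbon of 16 (C8 of the middle unit) to C4 of the quinone-methide oxocarbenium, again anti to the participating 3-O-galloyl group to set the 3,4-trans (4β) centre, while the C8 bromine on 6 blocks self-condensation so that near-equimolar amounts suffice.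

Step 13
Reactants: 18 protected trimer
Product: 19 (−)-epicatechin 3-O-gallate-(4β→8)-(−)-epigallocatechin 3-O-gallate-(4β→8)-(+)-catechin 3-O-gallate (target)
Conditions: H2 (1 atm), 20% Pd(OH)2/C, NaOAc (CH3CO2Na, 1.2 equiv), THF/MeOH/H2O 20:20:1, rt, 16 h; Celite filtration, Sephadex LH-20, lyophilisation
Reagents that add atoms: none
Why: Catalytic hydrogenolysis cleaves all 22 benzyl ethers and the aryl C–Br bond in one operation while esters, interflavan bonds and all eight stereocentres are inert, and NaOAc buffers the HBr that would otherwise threaten the acid-labile interflavan bonds.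

**Compound list**

1 | (−)-epicatechin, (2R,3R) | Oc1cc(O)c2c(c1)O[C@H](c1ccc(O)c(O)c1)[C@H](O)C2 | starting material

2 | 5,7,3',4'-tetra-O-benzyl-(−)-epicatechin | c1c(OCc9ccccc9)cc(OCc9ccccc9)c2c1O[C@H](c1ccc(OCc9ccccc9)c(OCc9ccccc9)c1)[C@H](O)C2 | intermediate

3 | (2R,3R,4S)-5,7,3',4'-tetra-O-benzyl-4β-(2-ethoxyethoxy)epicatechin | c1c(OCc9ccccc9)cc(OCc9ccccc9)c2c1O[C@H](c1ccc(OCc9ccccc9)c(OCc9ccccc9)c1)[C@H](O)[C@H]2OCCOCC | intermediate

4 | (2R,3R,4S)-8-bromo-5,7,3',4'-tetra-O-benzyl-4β-(2-ethoxyethoxy)epicatechin | Brc1c(OCc9ccccc9)cc(OCc9ccccc9)c2c1O[C@H](c1ccc(OCc9ccccc9)c(OCc9ccccc9)c1)[C@H](O)[C@H]2OCCOCC | intermediate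

5 | 3,4,5-tris(benzyloxy)benzoic acid | OC(=O)c1cc(OCc2ccccc2)c(OCc2ccccc2)c(OCc2ccccc2)c1 | starting material

6 | 8-bromo-5,7,3',4'-tetra-O-benzyl-4β-(2-ethoxyethoxy)epicatechin 3-O-[3,4,5-tris(benzyloxy)benzoate] (top electrophile) | Brc1c(OCc9ccccc9)cc(OCc9ccccc9)c2c1O[C@H](c1ccc(OCc9ccccc9)c(OCc9ccccc9)c1)[C@H](OC(=O)c1cc(OCc9ccccc9)c(OCc9ccccc9)c(OCc9ccccc9)c1)[C@H]2OCCOCC | intermediate

7 | (−)-epigallocatechin 3-O-gallate (EGCG), (2R,3R) | Oc1cc(O)c2c(c1)O[C@H](c1cc(O)c(O)c(O)c1)[C@H](OC(=O)c1cc(O)c(O)c(O)c1)C2 | starting material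

8 | (−)-epigallocatechin (EGC), (2R,3R) | Oc1cc(O)c2c(c1)O[C@H](c1cc(O)c(O)c(O)c1)[C@H](O)C2 | intermediate

9 | 5,7,3',4',5'-penta-O-benzyl-(−)-epigallocatechin | c1c(OCc9ccccc9)cc(OCc9ccccc9)c2c1O[C@H](c1cc(OCc9ccccc9)c(OCc9ccccc9)c(OCc9ccccc9)c1)[C@H](O)C2 | intermediate

10 | (2R,3R,4S)-5,7,3',4',5'-penta-O-benzyl-4β-(2-ethoxyethoxy)epigallocatechin | c1c(OCc9ccccc9)cc(OCc9ccccc9)c2c1O[C@H](c1cc(OCc9ccccc9)c(OCc9ccccc9)c(OCc9ccccc9)c1)[C@H](O)[C@H]2OCCOCC | intermediate

11 | 5,7,3',4',5'-penta-O-benzyl-4β-(2-ethoxyethoxy)epigallocatechin 3-O-[3,4,5-tris(benzyloxy)benzoate] (middle electrophile) | c1c(OCc9ccccc9)cc(OCc9ccccc9)c2c1O[C@H](c1cc(OCc9ccccc9)c(OCc9ccccc9)c(OCc9ccccc9)c1)[C@H](OC(=O)c1cc(OCc9ccccc9)c(OCc9ccccc9)c(OCc9ccccc9)c1)[C@H]2OCCOCC | intermediate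

12 | (+)-catechin, (2R,3S) | Oc1cc(O)c2c(c1)O[C@H](c1ccc(O)c(O)c1)[C@@H](O)C2 | starting material

13 | 5,7,3',4'-tetra-O-benzyl-(+)-catechin | c1c(OCc9ccccc9)cc(OCc9ccccc9)c2c1O[C@H](c1ccc(OCc9ccccc9)c(OCc9ccccc9)c1)[C@@H](O)C2 | intermediate

14 | 5,7,3',4'-tetra-O-benzyl-(+)-catechin 3-O-[3,4,5-tris(benzyloxy)benzoate] (bottom nucleophile) | c1c(OCc9ccccc9)cc(OCc9ccccc9)c2c1O[C@H](c1ccc(OCc9ccccc9)c(OCc9ccccc9)c1)[C@@H](OC(=O)c1cc(OCc9ccccc9)c(OCc9ccccc9)c(OCc9ccccc9)c1)C2 | intermediate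

15 | middle-unit 7-O-benzyl para-quinone-methide oxocarbenium triflate (C4 cation of 11 after loss of the ether) | C1=C2C(OCc9ccccc9)=CC(=[O+]Cc9ccccc9)C=C2O[C@H](c3cc(OCc9ccccc9)c(OCc9ccccc9)c(OCc9ccccc9)c3)[C@@H]1OC(=O)c1cc(OCc9ccccc9)c(OCc9ccccc9)c(OCc9ccccc9)c1.[O-]S(=O)(=O)C(F)(F)F | intermediate

16 | protected lower dimer: penta-O-benzyl-EGC 3-O-tribenzylgallate-(4β→8)-tetra-O-benzylcatechin 3-O-tribenzylgallate | O=C(O[C@@H]1[C@@H](c2c(OCc9ccccc9)cc(OCc9ccccc9)c3c2O[C@H](c2ccc(OCc9ccccc9)c(OCc9ccccc9)c2)[C@@H](OC(=O)c2cc(OCc9ccccc9)c(OCc9ccccc9)c(OCc9ccccc9)c2)C3)c2c(OCc9ccccc9)cc(OCc9ccccc9)cc2O[C@@H]1c1cc(OCc9ccccc9)c(OCc9ccccc9)c(OCc9ccccc9)c1)c1cc(OCc9ccccc9)c(OCc9ccccc9)c(OCc9ccccc9)c1 | intermediate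

17 | top-unit 8-bromo 7-O-benzyl para-quinone-methide oxocarbenium triflate (C4 cation of 6 after loss of the ether) | C1=C2C(OCc9ccccc9)=CC(=[O+]Cc9ccccc9)C(Br)=C2O[C@H](c3ccc(OCc9ccccc9)c(OCc9ccccc9)c3)[C@@H]1OC(=O)c1cc(OCc9ccccc9)c(OCc9ccccc9)c(OCc9ccccc9)c1.[O-]S(=O)(=O)C(F)(F)F | intermediate

18 | protected trimer: 8-bromo-tetra-O-benzylepicatechin 3-O-tribenzylgallate-(4β→8)-penta-O-benzyl-EGC 3-O-tribenzylgallate-(4β→8)-tetra-O-benzylcatechin 3-O-tribenzylgallate | O=C(O[C@@H]1[C@@H](c2c(OCc9ccccc9)cc(OCc9ccccc9)c3c2O[C@H](c2ccc(OCc9ccccc9)c(OCc9ccccc9)c2)[C@@H](OC(=O)c2cc(OCc9ccccc9)c(OCc9ccccc9)c(OCc9ccccc9)c2)C3)c2c(OCc9ccccc9)cc(OCc9ccccc9)c([C@H]3c4c(OCc9ccccc9)cc(OCc9ccccc9)c(Br)c4O[C@H](c4ccc(OCc9ccccc9)c(OCc9ccccc9)c4)[C@@H]3OC(=O)c3cc(OCc9ccccc9)c(OCc9ccccc9)c(OCc9ccccc9)c3)c2O[C@@H]1c1cc(OCc9ccccc9)c(OCc9ccccc9)c(OCc9ccccc9)c1)c1cc(OCc9ccccc9)c(OCc9ccccc9)c(OCc9ccccc9)c1 | intermediate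

19 | (−)-epicatechin 3-O-gallate-(4β→8)-(−)-epigallocatechin 3-O-gallate-(4β→8)-(+)-catechin 3-O-gallate; top unit (2R,3R,4R), middle unit (2R,3R,4S), bottom unit (2R,3S) | O=C(O[C@@H]1[C@@H](c2c(O)cc(O)c3c2O[C@H](c2ccc(O)c(O)c2)[C@@H](OC(=O)c2cc(O)c(O)c(O)c2)C3)c2c(O)cc(O)c([C@H]3c4c(O)cc(O)cc4O[C@H](c4ccc(O)c(O)c4)[C@@H]3OC(=O)c3cc(O)c(O)c(O)c3)c2O[C@@H]1c1cc(O)c(O)c(O)c1)c1cc(O)c(O)c(O)c1 | target

**Step count and risks**

Total step count: 13. Longest linear sequence: 7 steps (steps 5, 6, 7, 8, 11, 12, 13; 7 → 8 → 9 → 10 → 11 → 16 → 18 → 19).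

Three steps most likely to fail:

Step 12 (upper interflavan bond). The nucleophilic C8 of the middle unit in 16 is crowded by its own galloyl ester and the lower unit, and the acid can also reopen the existing interflavan bond. The fallback reverses the order of bond formation with orthogonal activation and sets out from 11. Treating 11 with 2,6-dimethylbenzenethiol and BF3·OEt2 in CH2Cl2 at −78 °C exchanges the C4 ether for sulfur and gives the 4β-(2,6-dimethylphenylthio) middle unit F2. F2 then serves as the C8 nucleophile toward bromo-capped 6 under BF3·OEt2 at −78 to −30 °C, where the thioether is inert to the hard Lewis acid, to give the top–middle dimer thioether F3. Thiophilic activation of F3 with AgBF4 in THF at 0 °C in the presence of 14 (2 equiv) forms the lower bond by the same conjugate addition and comes back to the route at 18.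

Step 11 (lower interflavan bond). The electron-withdrawing 3-O-galloyl group slows ionisation of 11, and its free C8 allows self-addition. The fallback sets out from 10, the more easily ionised 3-hydroxy electrophile. Coupling 10 with 14 (3 equiv) under TMSOTf in CH2Cl2 at −78 °C gives the lower dimer with a free middle 3-hydroxyl F1; attack is still exclusively anti to the 3-oxygen in this 2,3-cis series. Esterifying F1 with 5 (dicyclohexylcarbodiimide, 4-dimethylaminopyridine, CH2Cl2, rt to 40 °C) comes back to the route at 16.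

Step 13 (global deprotection with debromination). Incomplete C–Br cleavage, or HBr damage to the free oligomer, would compromise the last step. The fallback avoids the halogen cap and sets out from 3. Esterifying 3 with 5 (dicyclohexylcarbodiimide, 4-dimethylaminopyridine) gives the uncapped top electrophile F4. Adding F4 slowly to an excess of 16 (2 equiv, recovered) with TMSOTf at −78 °C gives the bromine-free protected trimer F5. Hydrogenolysis of F5 over Pd(OH)2/C in THF/MeOH/H2O without any additive comes back to the route at 19.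

**Further compounds**

F1 | step 11 | 5,7,3',4',5'-penta-O-benzylepigallocatechin-(4β→8)-5,7,3',4'-tetra-O-benzylcatechin 3-O-[3,4,5-tris(benzyloxy)benzoate], free 3-OH on the upper unit | O[C@@H]1[C@@H](c2c(OCc9ccccc9)cc(OCc9ccccc9)c3c2O[C@H](c2ccc(OCc9ccccc9)c(OCc9ccccc9)c2)[C@@H](OC(=O)c2cc(OCc9ccccc9)c(OCc9ccccc9)c(OCc9ccccc9)c2)C3)c2c(OCc9ccccc9)cc(OCc9ccccc9)cc2O[C@@H]1c1cc(OCc9ccccc9)c(OCc9ccccc9)c(OCc9ccccc9)c1

F2 | step 12 | 5,7,3',4',5'-penta-O-benzyl-4β-(2,6-dimethylphenylthio)epigallocatechin 3-O-[3,4,5-tris(benzyloxy)benzoate] | c1c(OCc9ccccc9)cc(OCc9ccccc9)c2c1O[C@H](c1cc(OCc9ccccc9)c(OCc9ccccc9)c(OCc9ccccc9)c1)[C@H](OC(=O)c1cc(OCc9ccccc9)c(OCc9ccccc9)c(OCc9ccccc9)c1)[C@H]2Sc1c(C)cccc1C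

F3 | step 12 | 8-bromo-tetra-O-benzylepicatechin 3-O-tribenzylgallate-(4β→8)-penta-O-benzyl-4β-(2,6-dimethylphenylthio)epigallocatechin 3-O-tribenzylgallate | O=C(O[C@@H]1[C@@H](Sc2c(C)cccc2C)c2c(OCc9ccccc9)cc(OCc9ccccc9)c([C@H]3c4c(OCc9ccccc9)cc(OCc9ccccc9)c(Br)c4O[C@H](c4ccc(OCc9ccccc9)c(OCc9ccccc9)c4)[C@@H]3OC(=O)c3cc(OCc9ccccc9)c(OCc9ccccc9)c(OCc9ccccc9)c3)c2O[C@@H]1c1cc(OCc9ccccc9)c(OCc9ccccc9)c(OCc9ccccc9)c1)c1cc(OCc9ccccc9)c(OCc9ccccc9)c(OCc9ccccc9)c1

F4 | step 13 | 5,7,3',4'-tetra-O-benzyl-4β-(2-ethoxyethoxy)epicatechin 3-O-[3,4,5-tris(benzyloxy)benzoate] | c1c(OCc9ccccc9)cc(OCc9ccccc9)c2c1O[C@H](c1ccc(OCc9ccccc9)c(OCc9ccccc9)c1)[C@H](OC(=O)c1cc(OCc9ccccc9)c(OCc9ccccc9)c(OCc9ccccc9)c1)[C@H]2OCCOCC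

F5 | step 13 | bromine-free protected trimer: tetra-O-benzylepicatechin 3-O-tribenzylgallate-(4β→8)-penta-O-benzyl-EGC 3-O-tribenzylgallate-(4β→8)-tetra-O-benzylcatechin 3-O-tribenzylgallate | O=C(O[C@@H]1[C@@H](c2c(OCc9ccccc9)cc(OCc9ccccc9)c3c2O[C@H](c2ccc(OCc9ccccc9)c(OCc9ccccc9)c2)[C@@H](OC(=O)c2cc(OCc9ccccc9)c(OCc9ccccc9)c(OCc9ccccc9)c2)C3)c2c(OCc9ccccc9)cc(OCc9ccccc9)c([C@H]3c4c(OCc9ccccc9)cc(OCc9ccccc9)cc4O[C@H](c4ccc(OCc9ccccc9)c(OCc9ccccc9)c4)[C@@H]3OC(=O)c3cc(OCc9ccccc9)c(OCc9ccccc9)c(OCc9ccccc9)c3)c2O[C@@H]1c1cc(OCc9ccccc9)c(OCc9ccccc9)c(OCc9ccccc9)c1)c1cc(OCc9ccccc9)c(OCc9ccccc9)c(OCc9ccccc9)c1
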